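Count first what the protic impurity takes from the charge, then what the clock can do with the rest.

| flask | starting material | protic impurity | remark | time |
|---|---|---|---|---|
| north | 0.10 M | 0.023 M | run made earlier |  |
| south-east | 0.10 M | 0.030 M | run made earlier |  |
| west | 0.10 M | 0.044 M | run made earlier |  |
| east | 0.19 M | 0.020 M | run made earlier |  |
| larch | 0.10 M | 0.0200 M |  | 25 min |
| birch | 0.20 M | 0.0400 M |  | 40 min |

| run | time / min | target / % | starting material / % |
|---|---|---|---|
| north | 1.00 | 0.6 | 65.5 |
| north | 3.00 | 3.9 | 50.6 |
| north | 6.00 | 8.6 | 32.2 |
| north | 8.00 | 15.3 | 22.2 |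
| north | 12.0 | 25.5 | 14.3 |
| south-east | 1.00 | 0.8 | 59.2 |
| south-east | 3.00 | 1.9 | 45.7 |
| south-east | 6.00 | 9.6 | 29.5 |
| south-east | 8.00 | 10.6 | 24.5 |
| south-east | 12.0 | 21.8 | 11.4 |
| west | 1.00 | 1.1 | 48.6 |
| west | 2.00 | 1.9 | 42.2 |
| west | 4.00 | 5.4 | 31.1 |
| west | 6.00 | 5.9 | 23.2 |
| west | 12.0 | 18.9 | 10.1 |
| east | 1.00 | 1.0 | 77.3 |
| east | 3.00 | 1.3 | 59.7 |
| east | 6.00 | 9.5 | 38.3 |
| east | 8.00 | 14.9 | 28.6 |
| east | 12.0 | 26.5 | 16.1 |

(scatter of a reading: 1 percentage point)



* which of the two ends with the higher amount of target, in percent of the starting material charged ("neither" if they lie within 2 percentage points) (larch / birch / neither)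
* target at the end, in percent of the starting material charged, larch
* target at the end, in percent of the starting material charged, birch

In the north run the starting material falls quickly before the first reading and then decays smoothly. Its readings at 3.00 min and 12.0 min give a first-order constant k = 0.140 min⁻¹, a half-life of 4.94 min. Run back to zero time, that line starts at 77.1%, and one minus impurity over starting material charged is 77.0%. So one impurity seems to remove one starting material. Call that part of the charge which outlasts the impurity the usable share, u: 80.0% for larch and 80.0% for birch.

One run could mislead, but the west run, with 0.044 M of impurity, reads back to 54.5% against a u of 56.0%. Birch doubles the starting material of larch, which might change the decay, but the east run at 0.19 M gives 0.144 min⁻¹. Larch then gets 5.06 half-lives and birch 8.10, which by this estimate leaves 2.39% and 0.291% of the charge as starting material.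

Yet target does not follow the starting material: at 12.0 min the north run still has, by this reckoning, 37.3% of its charge in an unseen pool, and the readings of that run stop there. This reckoning therefore commits to a ceiling of u on target in both flasks, and to birch, which has 15.0 min longer than larch for the pool to drain.

The forecast says birch, with 55% for larch and 71% for birch: “Birch wins through its longer time.”

Birch ends with 53.6% of target and larch with 45.2%.

    starting material → intermediate (k = 0.00239 s⁻¹)
    intermediate ⇌ target (K = 2.40, k = 0.00121 s⁻¹)
    2 starting material → self-condensation product (k = 2.72 × 10⁻⁵ M⁻¹ s⁻¹)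
    starting material + protic impurity → quenched substrate (k = 1.30 M⁻¹ s⁻¹)

Birch ends with 20.0% of quenched substrate, which is one minus u, and 0% of protic impurity, the limiting reagent of the quench. With K2 = 2.4, the equilibrium ratio of target to intermediate, u times K2/(1+K2) is 56.5% for birch; left until 400 min, birch holds 56.4% of target and 23.5% of intermediate. A flask like birch but charged with 0.34 M of starting material has u = 88.2%, so scaling birch's target by the usable shares gives 59.1%, and that flask ends with 59.0%.

(The runs come from a simulation for substances that don't exist; scatter was added.)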